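Flavan numbering is used throughout: O1, C2, C3, C4, C4a, C5, C6, C7, C8, C8a. Ring A is the benzo ring, ring C the pyran ring, ring B the aryl group on C2 (C1′–C6′), and C1″ is the benzylic carbon of the prenyl group.

## Analysis of the target

Compound 14 is a flavan: benzo ring A fused to dihydropyran ring C, with a 3-hydroxy-5-methoxyphenyl ring B on C2. Ring A is a phloroglucinol whose three oxygens are all different (C5–OMe, C7–OH, C8a–O1); it carries carbon at C4a and a prenyl group at C8, and only C6 bears hydrogen. C2 is the only stereocentre, and the given descriptor corresponds to (R) (O1 > C1′ > C3 > H). With no neighbouring centre to relay from, it must be set by a reagent and then survive as a benzylic ether. The sensitive groups are the prenyl olefin (hydrogenation, acid-induced addition of the C7 hydroxyl), two free phenols on different rings, and the benzylic C2–O1 bond. The real difficulty is regiochemical: C6 and C8 are both ortho to the C7 oxygen and both doubly activated, so electrophilic or Claisen prenylation does not tell them apart, while the three ring-A oxygens must be differentiated at the same time. The feature this route exploits is the triad C7(O)–C8(C)–C8a(O). C8a and C8 are neighbouring ring-A atoms that carry a former nucleophile (O1, tethered to C4a through C4–C3–C2) and a former electrophile (C1″), with the C7 oxygen beside them. That is the pattern left when a 3-alkoxyaryne takes up a nucleophile and then an electrophile.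

## Retrosynthetic reasoning

14 from 13. The two phenols are masked as MOM ethers. MOM is stable to alkoxide, hydrogenation and organolithium reagents, the C7–OMOM group helps direct and stabilise the ring-A carbanions of the key step, and both groups fall together under mild acid at the end.

13 from 9 (key disconnection). Two bonds on neighbouring ring-A atoms are cut at once, O1–C8a and C8–C1″, which opens ring C and removes the prenyl group. The precursor 9 is an open-chain 1,3-diarylpropan-1-ol whose ring A carries fluorine at the future C8a and hydrogen at the future C8. Forward, ring lithiation next to fluorine (10), loss of LiF to aryne 11, addition of the tethered alkoxide at C8a (12) and capture of the C8 carbanion by a prenyl electrophile must follow one another in one flask. The cut is made here because the aryne can place carbon only on C8, so the C6/C8 question never arises. The stereocentre is also a spectator: the bond formed is aryl C–O, so the carbinol configuration is carried over unchanged and no substitution at the benzylic carbon is needed.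

9 from 8. The C2–H bond is disconnected. The forward step is an enantioselective reduction of an aryl alkyl ketone, which is among the most dependable ways to set an isolated benzylic carbinol.

8 from 7, and 7 from 3 and 5 (through 6). The C3–C4 bond is cut as an enone. Forward, a crossed aldol condensation joins the two aromatic halves with all ring substituents already in place, and the C=C bond is then saturated. The carbonyl sits on the ring-B side, so the later carbinol is C2.

3 from 2, and 2 from 1. Ring A is traced to a symmetric 2,6-difluoro-4-hydroxybenzaldehyde. Because its two fluorines are equivalent, exchange of one for methoxy (the future C5–OMe) cannot give a regioisomer. The remaining fluorine is the aryne leaving group at the future C8a, and the formyl carbon becomes C4.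

5 from 4. The ring-B phenol is protected with the same MOM group so that one final operation frees both phenols.

## Alternatives that were turned down

Alternative 1: the textbook cut of O1–C2. Phenol-alcohol A1, with (1S) configuration and the prenyl group already on ring A, would be closed by a Mitsunobu reaction (PPh3, diisopropyl azodicarboxylate) with inversion. It was turned down for three reasons:
- The prenyl group must be on ring A before ring closure, and C-prenylation of a phloroglucinol ether is unselective between the two ortho carbons and between C and O.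
- The enone hydrogenation of a chalcone-type assembly would not spare the prenyl olefin, so the order of steps becomes awkward.
- Ring A would need three different oxygen substituents plus a free hydroxyl, which costs several protecting-group steps.

The route would be about four steps longer and leaves the hardest problem (C8 against C6) unsolved.

Alternative 2: cut O1–C2 and C3–C4 together. The forward step is an inverse-demand hetero-Diels–Alder reaction of ortho-quinone methide A2 with styrene A3 under a chiral phosphoric acid. It was turned down because:
- The new stereocentre arises on the styrene carbon, far from the catalyst-bound oxygen of A2, and the methide terminus of A2 is unsubstituted, so there is little basis for facial control.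
- The oxygen substituents of A3 are meta to the vinyl group and do not raise its nucleophilicity, so oligomerisation of A2 should compete.
- A2 must already carry the prenyl group, so the regiochemical problem is only moved, and the acid catalyst threatens the ortho-prenyl phenol.

Alternative 3: cut C8–C1″ by a late aromatic Claisen rearrangement. The 7-O-(1,1-dimethylallyl) ether A4 would rearrange [3,3] to the C8-prenyl phenol A6. It was turned down because:
- Both ortho positions of the C7 oxygen are free and similarly substituted, so the C6 isomer A5 is expected alongside A6, and the two differ only in the position of one substituent.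
- The rearrangement builds neither ring C nor the stereocentre, so the whole textbook flavan synthesis is still needed before it.
- About three extra steps go into making the tertiary allyl ether.

Key step: step 7

Assumption: ketone 4 is taken as a commercial building block, as is aldehyde 1.
Remark on the chemistry: the given stereodescriptor corresponds to (2R); the antipode would follow from the enantiomeric catalyst in step 6.

## Route

Step 1
Reactants: 1 2,6-difluoro-4-hydroxybenzaldehyde
Product: 2 2,6-difluoro-4-(methoxymethoxy)benzaldehyde
Conditions: chloromethyl methyl ether, K2CO3, acetone, 0 °C to rt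
Reagents that add atoms: chloromethyl methyl ether, COCCl
Why: O-alkylation of an acidic para-formyl phenoxide (Williamson type); the MOM ether is stable to all basic and reductive steps that follow and later assists ring lithiation.

Step 2
Reactants: 2 2,6-difluoro-4-(methoxymethoxy)benzaldehyde
Product: 3 2-fluoro-6-methoxy-4-(methoxymethoxy)benzaldehyde
Conditions: NaOMe (1.1 equiv), MeOH/THF, 0 to 40 °C
Reagents that add atoms: sodium methoxide, [Na+].[O-]C
Why: Nucleophilic aromatic substitution (addition–elimination) ortho to the formyl group; the two fluorines are equivalent, so only one product can form, and the new methoxy group deactivates the ring toward a second exchange.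

Step 3
Reactants: 4 1-(3-hydroxy-5-methoxyphenyl)ethan-1-one
Product: 5 1-[3-methoxy-5-(methoxymethoxy)phenyl]ethan-1-one
Conditions: chloromethyl methyl ether, K2CO3, acetone, 0 °C to rt
Reagents that add atoms: chloromethyl methyl ether, COCCl
Why: Phenol O-alkylation as in step 1; the ketone is not enolised by K2CO3 under these conditions.

Step 4
Reactants: 3 2-fluoro-6-methoxy-4-(methoxymethoxy)benzaldehyde; 5 1-[3-methoxy-5-(methoxymethoxy)phenyl]ethan-1-one
Product: 7 (2E)-3-[2-fluoro-6-methoxy-4-(methoxymethoxy)phenyl]-1-[3-methoxy-5-(methoxymethoxy)phenyl]prop-2-en-1-one, via aldol adduct 6 (not isolated)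
Conditions: KOH, EtOH, 0 °C to rt
Reagents that add atoms: none
Why: Claisen–Schmidt condensation: only 5 can enolise and 3 is a non-enolisable aldehyde, so a single crossed aldol 6 forms and loses water by E1cB elimination to the (E)-enone; MOM ethers are base-stable.

Step 5
Reactants: 7 (2E)-3-[2-fluoro-6-methoxy-4-(methoxymethoxy)phenyl]-1-[3-methoxy-5-(methoxymethoxy)phenyl]prop-2-en-1-one
Product: 8 3-[2-fluoro-6-methoxy-4-(methoxymethoxy)phenyl]-1-[3-methoxy-5-(methoxymethoxy)phenyl]propan-1-one
Conditions: H2 (1 atm), 5% Pd/C, Ph2S (cat.), EtOAc, rt
Reagents that add atoms: none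
Why: Heterogeneous hydrogenation of the conjugated C=C bond; the sulfide-moderated catalyst should leave the aryl ketone, the aryl fluoride and the MOM ethers untouched.

Step 6
Reactants: 8 3-[2-fluoro-6-methoxy-4-(methoxymethoxy)phenyl]-1-[3-methoxy-5-(methoxymethoxy)phenyl]propan-1-one
Product: 9 (1R)-3-[2-fluoro-6-methoxy-4-(methoxymethoxy)phenyl]-1-[3-methoxy-5-(methoxymethoxy)phenyl]propan-1-ol
Conditions: RuCl[(R,R)-TsDPEN](p-cymene) (1 mol %), HCO2H/Et3N (5:2), 30 °C
Reagents that add atoms: none
Why: Noyori-type asymmetric transfer hydrogenation of an aryl alkyl ketone; the (R,R)-catalyst should deliver hydride to the Si face through the six-membered outer-sphere transition state with a CH–π contact to ring B, giving the (R)-carbinol, which is the future C2.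

Step 7
Reactants: 9 (1R)-3-[2-fluoro-6-methoxy-4-(methoxymethoxy)phenyl]-1-[3-methoxy-5-(methoxymethoxy)phenyl]propan-1-ol
Product: 13 (2R)-5-methoxy-7-(methoxymethoxy)-2-[3-methoxy-5-(methoxymethoxy)phenyl]-8-(3-methylbut-2-en-1-yl)-3,4-dihydro-2H-chromene, via ring-lithiated lithium alkoxide 10 (not isolated), via aryne alkoxide 11 (not isolated), via 8-lithiochromane 12 (not isolated)
Conditions: s-BuLi (2.1 equiv), THF (0.02 M), −78 °C, 1 h; warm to 0 °C, 1 h; recool to −78 °C; CuBr·SMe2 (10 mol %), 1-bromo-3-methylbut-2-ene (1.5 equiv), −78 °C to rt
Reagents that add atoms: 1-bromo-3-methylbut-2-ene (prenyl bromide), CC(C)=CCBr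
Why: The first equivalent of s-BuLi forms the lithium alkoxide and the second removes the ring-A hydrogen flanked by fluorine and OMOM, the most acidic aryl C–H in the molecule, to give 10, which loses LiF on warming to the 3-alkoxyaryne 11. The tethered alkoxide then adds to the aryne carbon C8a in a 6-exo-dig closure of ring C (bond O1–C8a), leaving the carbanion on C8 as aryllithium 12. The side of addition is fixed twice over: the three-atom tether can reach only C8a, and a 3-alkoxyaryne takes nucleophiles at the carbon remote from the alkoxy group because the charge then develops on C8 next to the C7 oxygen, where it is stabilised inductively and chelated by the MOM group. Aryllithium 12, flanked by O1 and OMOM, is transmetallated by catalytic CuBr·SMe2 and allylated at the primary carbon of prenyl bromide (SN2, since the other allyl terminus is fully substituted), forming C8–C1″. The closest known reaction types are aryne ring closures of halogenoaryl-alkanols and -alkylamines to chromans and indolines, nucleophile–aryne–electrophile sequences, and copper-mediated prenylation of ortho-lithiated MOM aryl ethers. No new stereocentre is formed, and because the bond made to oxygen is the aryl C8a–O bond, the (R)-carbinol centre of 9 becomes C2 of 13 with retention. The step needs lithiation next to fluorine rather than at the C–H positions lying between two oxygens on rings A and B; this should be secured kinetically at −78 °C by the acidifying fluorine acting together with OMOM. It also needs intramolecular capture of the aryne to outrun capture by aryllithium species, which dilution and the absence of excess base or amine should favour.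

Step 8
Reactants: 13 (2R)-5-methoxy-7-(methoxymethoxy)-2-[3-methoxy-5-(methoxymethoxy)phenyl]-8-(3-methylbut-2-en-1-yl)-3,4-dihydro-2H-chromene
Product: 14 3-[(2R)-7-hydroxy-5-methoxy-8-(3-methylbut-2-en-1-yl)-3,4-dihydro-2H-chromen-2-yl]-5-methoxyphenol
Conditions: 3 M aq HCl, MeOH, 25 to 40 °C
Reagents that add atoms: none
Why: Acid-catalysed acetal exchange of both aryl MOM ethers with methanol, the usual way to unmask prenylated phenols; the meta-oxygen pattern of ring B gives no resonance support to a C2 cation, so the stereocentre should be safe, and mild conditions should keep the C7 hydroxyl from adding to the prenyl olefin.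

## Compound list

1 | 2,6-difluoro-4-hydroxybenzaldehyde | O=Cc1c(F)cc(O)cc1F | starting material
2 | 2,6-difluoro-4-(methoxymethoxy)benzaldehyde | O=Cc1c(F)cc(OCOC)cc1F | intermediate
3 | 2-fluoro-6-methoxy-4-(methoxymethoxy)benzaldehyde | O=Cc1c(F)cc(OCOC)cc1OC | intermediate
4 | 1-(3-hydroxy-5-methoxyphenyl)ethan-1-one | CC(=O)c1cc(O)cc(OC)c1 | starting material
5 | 1-[3-methoxy-5-(methoxymethoxy)phenyl]ethan-1-one | CC(=O)c1cc(OC)cc(OCOC)c1 | intermediate
6 | 3-[2-fluoro-6-methoxy-4-(methoxymethoxy)phenyl]-3-hydroxy-1-[3-methoxy-5-(methoxymethoxy)phenyl]propan-1-one (racemic aldol adduct) | COCOc1cc(OC)cc(c1)C(=O)CC(O)c1c(F)cc(OCOC)cc1OC | intermediate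
7 | (2E)-3-[2-fluoro-6-methoxy-4-(methoxymethoxy)phenyl]-1-[3-methoxy-5-(methoxymethoxy)phenyl]prop-2-en-1-one | COCOc1cc(OC)cc(c1)C(=O)/C=C/c1c(F)cc(OCOC)cc1OC | intermediate
8 | 3-[2-fluoro-6-methoxy-4-(methoxymethoxy)phenyl]-1-[3-methoxy-5-(methoxymethoxy)phenyl]propan-1-one | COCOc1cc(OC)cc(c1)C(=O)CCc1c(F)cc(OCOC)cc1OC | intermediate
9 | (1R)-3-[2-fluoro-6-methoxy-4-(methoxymethoxy)phenyl]-1-[3-methoxy-5-(methoxymethoxy)phenyl]propan-1-ol | O[C@H](CCc1c(F)cc(OCOC)cc1OC)c1cc(OC)cc(OCOC)c1 | intermediate
10 | lithium (1R)-3-[2-fluoro-3-lithio-6-methoxy-4-(methoxymethoxy)phenyl]-1-[3-methoxy-5-(methoxymethoxy)phenyl]propan-1-olate | [Li]O[C@H](CCc1c(F)c([Li])c(OCOC)cc1OC)c1cc(OC)cc(OCOC)c1 | intermediate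
11 | lithium (1R)-3-[2,3-didehydro-6-methoxy-4-(methoxymethoxy)phenyl]-1-[3-methoxy-5-(methoxymethoxy)phenyl]propan-1-olate (aryne) | [Li]O[C@H](CCC1=C(OC)C=C(OCOC)C#C1)c1cc(OC)cc(OCOC)c1 | intermediate
12 | (2R)-8-lithio-5-methoxy-7-(methoxymethoxy)-2-[3-methoxy-5-(methoxymethoxy)phenyl]-3,4-dihydro-2H-chromene | COCOc1cc(OC)cc([C@H]2CCc3c(OC)cc(OCOC)c([Li])c3O2)c1 | intermediate
13 | (2R)-5-methoxy-7-(methoxymethoxy)-2-[3-methoxy-5-(methoxymethoxy)phenyl]-8-(3-methylbut-2-en-1-yl)-3,4-dihydro-2H-chromene | COCOc1cc(OC)cc([C@H]2CCc3c(OC)cc(OCOC)c(CC=C(C)C)c3O2)c1 | intermediate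
14 | 3-[(2R)-7-hydroxy-5-methoxy-8-(3-methylbut-2-en-1-yl)-3,4-dihydro-2H-chromen-2-yl]-5-methoxyphenol | COc1cc(O)cc([C@H]2CCc3c(OC)cc(O)c(CC=C(C)C)c3O2)c1 | target

## Step count and least certain steps

Total: 8 steps. Longest linear sequence: 7 steps (steps 1, 2, 4, 5, 6, 7, 8); step 3 is the one-step side branch.

Step 7 (key step). Three things may go wrong:
- Lithiation may occur in part at a C–H lying between two oxygens (ring A C6 or ring B C4′) instead of next to fluorine.
- The lithium alkoxide may add sluggishly, so that the aryne is consumed by aryllithium species and oligomerises.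
- The hindered C8 carbanion may be protonated instead of allylated.

Fallback: from 9 the ring closure and the prenylation would be separated. Treatment of 9 with lithium 2,2,6,6-tetramethylpiperidide (LiTMP, 3 equiv, THF, −78 to 0 °C) should deprotonate reversibly only where fluorine provides the acidity. It should also keep the standing concentration of aryllithium low, and after aryne closure the amine protonates C8. This would give (2R)-5-methoxy-7-(methoxymethoxy)-2-[3-methoxy-5-(methoxymethoxy)phenyl]-3,4-dihydro-2H-chromene F1. Bromination with N-bromosuccinimide (CH2Cl2, −40 °C) should take place on the more electron-rich ring A, at C8 (para to the C5 methoxy group and less crowded than C6), to give the 8-bromo compound (2R)-8-bromo-5-methoxy-7-(methoxymethoxy)-2-[3-methoxy-5-(methoxymethoxy)phenyl]-3,4-dihydro-2H-chromene F2. Bromine–lithium exchange (n-BuLi, THF, −78 °C) then regenerates 12, and CuBr·SMe2 with prenyl bromide returns the route to 13.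

Step 8. The acid needed for MOM cleavage may also protonate the prenyl olefin, after which the C7 hydroxyl closes a dimethylpyran ring. Fallback: from 9 the sequence of step 7 would be run with allyl bromide as the electrophile (through 10, 11 and 12) to give (2R)-5-methoxy-7-(methoxymethoxy)-2-[3-methoxy-5-(methoxymethoxy)phenyl]-8-(prop-2-en-1-yl)-3,4-dihydro-2H-chromene F3. Its allyl group cannot form a tertiary cation, so HCl in MeOH should give 3-[(2R)-7-hydroxy-5-methoxy-8-(prop-2-en-1-yl)-3,4-dihydro-2H-chromen-2-yl]-5-methoxyphenol F4 without risk. Olefin cross-metathesis of F4 with excess 2-methylbut-2-ene (second-generation Grubbs catalyst, CH2Cl2, 40 °C), a neutral reaction that tolerates free phenols, then turns allyl into prenyl and arrives at 14.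

Step 5. Hydrogenation may run on to reduce the aryl ketone, which would give racemic carbinol or a methylene group. Fallback: from 7 the two reductions would be merged into one transfer-hydrogenation operation with RuCl[(R,R)-TsDPEN](p-cymene) and HCO2Na in water/MeOH at 40 °C. The ruthenium hydride first adds in conjugate fashion to the enone and then reduces the ketone enantioselectively, so 8 is only passed through and the route is rejoined at 9.

Step 4. Aldol addition to the doubly ortho-substituted aldehyde may be slow, and on long exposure hydroxide or ethoxide may displace the ring-A fluorine. Fallback: from 3 and 5 the bond would be made under non-nucleophilic conditions. The lithium enolate of 5 (LiN(iPr)2, THF, −78 °C) adds to 3 to give aldol 6, now isolated. Methanesulfonyl chloride and Et3N (CH2Cl2, 0 °C to rt) convert it to 3-[2-fluoro-6-methoxy-4-(methoxymethoxy)phenyl]-1-[3-methoxy-5-(methoxymethoxy)phenyl]-3-oxopropyl methanesulfonate F5, which eliminates in the same flask to 7.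

## Further compounds

F1 | step 7 | (2R)-5-methoxy-7-(methoxymethoxy)-2-[3-methoxy-5-(methoxymethoxy)phenyl]-3,4-dihydro-2H-chromene | COCOc1cc(OC)cc([C@H]2CCc3c(OC)cc(OCOC)cc3O2)c1
F2 | step 7 | (2R)-8-bromo-5-methoxy-7-(methoxymethoxy)-2-[3-methoxy-5-(methoxymethoxy)phenyl]-3,4-dihydro-2H-chromene | COCOc1cc(OC)cc([C@H]2CCc3c(OC)cc(OCOC)c(Br)c3O2)c1
F3 | step 8 | (2R)-5-methoxy-7-(methoxymethoxy)-2-[3-methoxy-5-(methoxymethoxy)phenyl]-8-(prop-2-en-1-yl)-3,4-dihydro-2H-chromene | COCOc1cc(OC)cc([C@H]2CCc3c(OC)cc(OCOC)c(CC=C)c3O2)c1
F4 | step 8 | 3-[(2R)-7-hydroxy-5-methoxy-8-(prop-2-en-1-yl)-3,4-dihydro-2H-chromen-2-yl]-5-methoxyphenol | COc1cc(O)cc([C@H]2CCc3c(OC)cc(O)c(CC=C)c3O2)c1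
F0 | step 5 | none | none
F5 | step 4 | 3-[2-fluoro-6-methoxy-4-(methoxymethoxy)phenyl]-1-[3-methoxy-5-(methoxymethoxy)phenyl]-3-oxopropyl methanesulfonate | COCOc1cc(OC)cc(c1)C(=O)CC(OS(C)(=O)=O)c1c(F)cc(OCOC)cc1OC
A1 | alternative 1 | (1S)-3-[2-hydroxy-6-methoxy-4-(methoxymethoxy)-3-(3-methylbut-2-en-1-yl)phenyl]-1-[3-methoxy-5-(methoxymethoxy)phenyl]propan-1-ol | O[C@@H](CCc1c(O)c(CC=C(C)C)c(OCOC)cc1OC)c1cc(OC)cc(OCOC)c1
A2 | alternative 2 | 3-methoxy-5-(methoxymethoxy)-2-methylidene-6-(3-methylbut-2-en-1-yl)cyclohexa-3,5-dien-1-one | C=C1C(OC)=CC(OCOC)=C(CC=C(C)C)C1=O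
A3 | alternative 2 | 1-ethenyl-3-methoxy-5-(methoxymethoxy)benzene | C=Cc1cc(OC)cc(OCOC)c1
A4 | alternative 3 | (2R)-5-methoxy-2-[3-methoxy-5-(methoxymethoxy)phenyl]-7-[(2-methylbut-3-en-2-yl)oxy]-3,4-dihydro-2H-chromene | COCOc1cc(OC)cc([C@H]2CCc3c(OC)cc(OC(C)(C)C=C)cc3O2)c1
A5 | alternative 3 | (2R)-5-methoxy-2-[3-methoxy-5-(methoxymethoxy)phenyl]-6-(3-methylbut-2-en-1-yl)-3,4-dihydro-2H-chromen-7-ol | COCOc1cc(OC)cc([C@H]2CCc3c(OC)c(CC=C(C)C)c(O)cc3O2)c1
A6 | alternative 3 | (2R)-5-methoxy-2-[3-methoxy-5-(methoxymethoxy)phenyl]-8-(3-methylbut-2-en-1-yl)-3,4-dihydro-2H-chromen-7-ol | COCOc1cc(OC)cc([C@H]2CCc3c(OC)cc(O)c(CC=C(C)C)c3O2)c1
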